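**Conventions.** Target numbering is used for every compound: ring carbons C1 (ketone), C2, C3 (OH), C4 (CH3), C5, C6 (lactone O), C7, C8 (angelate), C9, C10 (CH3, OAc); lactone carbons C11 (=C13H2) and C12 (C=O). α is the face carrying the C7–C11 bond, the C8 oxygen and the C10 oxygen; β is the opposite face (C10 methyl, C3 oxygen, C4 methyl).

**Assumption.** The crotylborane made from (–)-α-pinene is taken to add to the Re face of aldehyde 12, as it does with simple aldehydes; if the sense were reversed, the enantiomeric reagent would be used.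

## Analysis of the target

The target 34 is a saturated ten-membered carbocycle (C1–C10), cis-fused at C6–C7 to an α-methylene-γ-butyrolactone (O–C6, C7–C11, C11=C13, C12=O). It has six stereocentres: C3 (R, free hydroxyl), C4 (S, methyl), C6 (S), C7 (S), C8 (R, angelate) and C10 (S, tertiary acetate with methyl). C6, C7 and C8 are contiguous, with H-6 and H-7 cis and the C8 oxygen cis to C11. The C3/C4 pair and C10 are separated from this triad by the C5 and C9 methylenes and the C1 ketone. The sensitive groups are the α-methylene lactone (Michael acceptor), the angelate (Z to E isomerisation with bases and nucleophiles), the C1/C3 β-hydroxy ketone (retro-aldol, dehydration) and the tertiary α-acyloxy ketone. The difficulty is that a ring of this size with no alkene gives little stereocontrol and is costly to close directly, so the stereocentres must be in place before the ring exists. The feature used is that the C1 ketone faces the oxygen-bearing C6 across the ring. A C1–C6 bond turns the ring into a decalin (ring A: C1–C6; ring B: C1, C6–C10), and cleaving that bond again can leave the ketone at C1 and a C5≡C6 alkyne. That alkyne is γ,δ to the C12 acid, so it guides the lactone oxygen to C6.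

## Retrosynthetic reasoning

**C3–O–Si, C6–H and O–C6.** Target 34 is traced to silyl ether 33, then to enol lactone 32 by removing the hydrogens at C5 and C6, and then to alkynoic acid 31 by cutting the O–C6 bond. Forward, the acid adds 5-exo to the alkyne and a hydride is delivered to the acyloxocarbenium ion at C6. This sets C6 last, next to the fixed C7 and C8 centres.

**C1–C6 (key).** Alkynone 31 is reconnected between C1 and C6 to the epoxy ketone 28, with hydrazide 29 as the trigger. No other ring bond pairs a ketone with a γ,δ-alkynoic acid in this way. The gain is that all stereocentres but C6 sit on a rigid decalin and the medium ring is released, not closed. Forward, the fusion bond must break with loss of dinitrogen and sulfinate.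

**Oxidation levels at C12, C5 and C1/C6.** Acid 28 comes from keto enal 27, diol 26 and epoxy alcohol 25, and 25 from allylic alcohol 24. The C12 acid is therefore an isopropenyl methyl until late. An earlier acid would lactonise onto a free C8 hydroxyl, and an acrylate would not survive hydride and enolate steps. The C5 hydroxyl steers the epoxidation to the C1=C6 alkene before it is oxidised.

**Acyl–O bonds at C8 and C10.** Alcohol 24 is traced through 23 and 22 to diol 19 and angelic acid 20. The base-sensitive angelate enters after every strongly basic or reducing step.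

**C1–C2 and the C3 carbinol.** Diol 19 goes back through 18 and 17 to ketone 16, and 16 to bromo ketone 15 by cutting C1–C2. Forward, only the methyl-side enolate of 15 can close a six-membered ring onto the vinyl bromide. The C3 alcohol then arises by hydride attack anti to the C4 methyl.

**C4–C5.** Ketone 15 is traced through 14 and 13 to bromo enal 12 by cutting C4–C5 (crotylboration, then Wacker oxidation). Stereocentres on ring A and ring B cannot control each other across the planar C1=C6 alkene. C4 is therefore set by the reagent, and C3 is set from C4.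

**C5–C6 and C1–Br.** Enal 12 comes from ketone 11 by haloformylation. C10 is quaternary, so the ketone can enolise only towards C6. Ketone 11 is the silylene-protected form of keto diol 10.

**Ring B oxygens.** Keto diol 10 is traced through triol 8, epoxide 7, diol 6 and epoxide 3 to carveol 2 and (R)-carvone 1. Carvone supplies C7, the C10 methyl, the C1 oxygen and the isopropenyl group that becomes C11–C13. Two hydroxyl-directed epoxidations place the C10 and C8 oxygens cis to the side chain.

## Alternatives that were turned down

**Alternative 1:** The ring is disconnected at C1–C2 and C7–C8. Forward, a [2+2] photocycloaddition joins an enone and a bis(silyloxy)cyclobutene held in one molecule, and heating then breaks C2–C7 and C1–C8, so three small rings open to the ten-membered trione A1.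
- For: two skeletal bonds and the ring arise in one operation without the entropy of a direct closure, and C3, C4 and C10 come from the chiral pool.
- Against: A1 carries ketones at C1, C6 and C8 around an unsubstituted C7. The three-carbon lactone unit must still be attached at C7, the three ketones told apart, and C6, C7 and C8 set on a flexible ring. The regiochemistry of the photoaddition is a further open point.
- Comparison: it is stronger in bond construction and likely shorter to the ring. The chosen route instead has the C7/C8 pair and C10 fixed on a bicycle before the ring exists, leaving only C6.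

**Alternative 2:** The ring is disconnected at C5–C6. Forward, the C4=C5 alkene is hydroborated anti to the C3 silyl ether, and the C5 borane couples with a C6 bromofuran under palladium catalysis, giving the furan-fused ring A2.
- For: it is convergent, the coupling type is well established, C4 is set in the same step, and the furan is a robust latent lactone.
- Against: a ten-membered ring is closed head-on, so dilution and transannular strain apply. C4 rests on acyclic 1,2-induction. The furan must later be oxidised and reduced to the cis lactone and methylenated at C11, which puts C6 and C7 back on the flexible ring.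
- Comparison: it is at least as convergent. The chosen route offers ring formation without a closure event and has C7 fixed from the start.

**Alternative 3:** The ring is disconnected at C7–C8. Forward, tin–lithium exchange at C8 of a 13-membered α-stannyl allyl ether triggers a [2,3] shift that forms C7–C8, breaks O–C13, creates the C11=C13 methylene and contracts the ring to A3.
- For: one step forms a skeletal bond, two stereocentres and the exocyclic methylene, and a 13-membered ether is easier to close than a ten-membered carbocycle.
- Against: the C7/C8 outcome depends on the conformation of a large ring in the transition state. The stannyl ether stereocentre and a macro-etherification must be prepared. A3 still needs oxidation of C12, lactonisation onto C6 and several protecting-group changes.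
- Comparison: it does more construction in the key step. The chosen route pays with a longer run to the precursor, but its key step makes no stereocentre and has a close precedent.

Key step: step 23

## Route

Step 1
Reactants: 1 (R)-(–)-carvone
Product: 2 (1R,5R)-cis-carveol (C1–OH α)
Conditions: NaBH4, CeCl3·7H2O, MeOH, –78 to 0 °C
Reagents that add atoms: none
Why: Luche 1,2-reduction; hydride adds to the half-chair with the isopropenyl group equatorial so that the hydroxyl ends cis to it.

Step 2
Reactants: 2 cis-carveol
Product: 3 9α,10α-epoxy alcohol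
Conditions: VO(acac)2 (cat.), t-BuOOH, CH2Cl2, 0 to 23 °C
Reagents that add atoms: tert-butyl hydroperoxide CC(C)(C)OO
Why: Hydroxyl-directed epoxidation through the vanadate ester puts the oxygen on the face of the C1 hydroxyl, which fixes the C10 oxygen on the α face; the isopropenyl alkene is not allylic to the hydroxyl and is left.

Step 3
Reactants: 3 epoxy alcohol
Product: 6 tertiary allylic diol (1α,10α-dihydroxy-8-ene), via hydroxy selenide 4 (not isolated), via selenoxide 5 (not isolated)
Conditions: PhSeSePh, NaBH4, EtOH, 78 °C; then 30% H2O2, THF, 0 to 23 °C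
Reagents that add atoms: none
Why: The selenolate opens the epoxide at the less substituted C9 (trans-diaxial), and selenoxide syn-elimination can only go towards C8 because C10 has no hydrogen; C10 keeps its configuration.

Step 4
Reactants: 6 allylic diol
Product: 7 8α,9α-epoxy diol
Conditions: VO(acac)2 (cat.), t-BuOOH, CH2Cl2, 23 °C
Reagents that add atoms: tert-butyl hydroperoxide CC(C)(C)OO
Why: Directed epoxidation by the tertiary allylic C10 hydroxyl (the C1 hydroxyl lies on the same face) delivers oxygen to the α face of C8=C9 in spite of the neighbouring isopropenyl group.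

Step 5
Reactants: 7 epoxy diol
Product: 8 1α,8α,10α-triol
Conditions: NaAlH2(OCH2CH2OCH3)2, THF, 0 to 23 °C
Reagents that add atoms: none
Why: Hydride opens the epoxide at C9, the trans-diaxial (Fürst–Plattner) mode that keeps the isopropenyl group equatorial and avoids the more hindered C8; the C8 oxygen stays α, giving the cis-1,3-diol.

Step 6
Reactants: 8 triol
Product: 10 keto diol (1-oxo-8α,10α-diol), via stannylene acetal 9 (not isolated)
Conditions: Bu2SnO, MeOH, 65 °C; evaporate; then N-bromosuccinimide, CHCl3, 23 °C
Reagents that add atoms: none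
Why: The cis-vicinal C1/C10 diol forms the five-membered stannylene acetal, and brominolysis oxidises the only secondary carbinol inside it; the C8 hydroxyl is not part of the acetal.

Step 7
Reactants: 10 keto diol
Product: 11 8α,10α-O-(di-tert-butylsilylene) ketone
Conditions: (t-Bu)2Si(OTf)2, 2,6-lutidine, CH2Cl2, 0 to 23 °C
Reagents that add atoms: di-tert-butylsilyl bis(trifluoromethanesulfonate) CC(C)(C)[Si](OS(=O)(=O)C(F)(F)F)(OS(=O)(=O)C(F)(F)F)C(C)(C)C
Why: The 1,3-diaxial diol is bridged as a six-membered dialkoxysilane, one group that masks both hydroxyls through the acidic, basic and hydride steps that follow.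

Step 8
Reactants: 11 silylene ketone
Product: 12 1-bromo-6-formyl cyclohexene (C1=C6, C5 as CHO)
Conditions: PBr3, DMF, CHCl3, 0 to 50 °C; aq. NaOAc
Reagents that add atoms: N,N-dimethylformamide CN(C)C=O; phosphorus tribromide BrP(Br)Br; water O
Why: Vilsmeier–Haack–Arnold haloformylation; C10 is quaternary, so the ketone enolises only towards C6, which places the formyl carbon (C5) on C6 and bromide on C1 of a tetrasubstituted alkene.

Step 9
Reactants: 12 bromo enal
Product: 13 anti homoallylic alcohol (C4 R, C5 R; C4 methyl and C5 hydroxyl both β after ring closure)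
Conditions: (E)-crotyl-B(Ipc)2 [trans-2-butene, n-BuLi, t-BuOK; (+)-Ipc2BOMe; BF3·OEt2], THF, –78 °C; then NaBO3·4H2O, 23 °C
Reagents that add atoms: (E)-crotyldiisopinocampheylborane from (–)-α-pinene C/C=C/CB([C@H]1C[C@H]2C[C@@H]([C@@H]1C)C2(C)C)[C@H]1C[C@H]2C[C@@H]([C@@H]1C)C2(C)C
Why: Asymmetric crotylboration through a chair six-membered transition state; the E reagent gives the anti adduct and the isopinocampheyl groups select the Re face of the aldehyde, so C4 is set by the reagent, independent of the remote ring B centres.

Step 10
Reactants: 13 homoallylic alcohol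
Product: 14 C5 4-methoxybenzyl ether
Conditions: NaH, 4-MeOC6H4CH2Cl, Bu4NI (cat.), DMF, 0 to 23 °C
Reagents that add atoms: 4-methoxybenzyl chloride COc1ccc(CCl)cc1
Why: Williamson etherification; the ether keeps the future β-hydroxy ketone from retro-aldol cleavage and can later be removed oxidatively beside silyl ethers and esters.

Step 11
Reactants: 14 ether
Product: 15 methyl ketone (C3=O, C2 methyl)
Conditions: PdCl2 (cat.), CuCl, O2 (1 atm), DMF/H2O, 23 °C
Reagents that add atoms: water O
Why: Tsuji–Wacker oxidation; the monosubstituted vinyl group reacts much faster than the 1,1-disubstituted isopropenyl group and gives the Markovnikov methyl ketone.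

Step 12
Reactants: 15 bromo methyl ketone
Product: 16 octalin ketone (ring A closed, C1=C6, C3=O)
Conditions: Pd(PPh3)4 (cat.), t-BuOK, THF, 23 °C
Reagents that add atoms: none
Why: Palladium-catalysed intramolecular α-alkenylation of a ketone enolate with a vinyl bromide; only the methyl-side enolate can reach C1 in a six-membered ring, so C1–C2 forms and the tetrasubstituted alkene stays at the ring fusion.

Step 13
Reactants: 16 ketone
Product: 17 C3 β-alcohol
Conditions: LiBH(s-Bu)3, THF, –78 °C; then NaOH, H2O2
Reagents that add atoms: none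
Why: The bulky hydride approaches C3 anti to the adjacent β methyl and the β C5 ether, so the hydroxyl ends cis to the C4 methyl.

Step 14
Reactants: 17 alcohol
Product: 18 C3 tert-butyldimethylsilyl ether
Conditions: TBSOTf, 2,6-lutidine, CH2Cl2, –78 to 0 °C
Reagents that add atoms: tert-butyldimethylsilyl trifluoromethanesulfonate CC(C)(C)[Si](C)(C)OS(=O)(=O)C(F)(F)F
Why: Standard silylation of a secondary alcohol; this ether is carried to the last step.

Step 15
Reactants: 18 silylene
Product: 19 8α,10α-diol
Conditions: HF·pyridine, pyridine, THF, 0 °C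
Reagents that add atoms: none
Why: Buffered fluoride cleaves the dialkoxysilane faster than the hindered secondary silyl ether, and the non-acidic medium does not ionise the tertiary allylic C10 alcohol.

Step 16
Reactants: 19 diol; 20 angelic acid
Product: 22 C8 angelate, via mixed anhydride 21 (not isolated)
Conditions: 2,4,6-Cl3C6H2COCl, Et3N, toluene, 23 °C; then 19, 80 °C
Reagents that add atoms: none
Why: Yamaguchi-type esterification through the mixed anhydride without a nucleophilic amine catalyst, which avoids angelate to tiglate isomerisation; only the secondary C8 hydroxyl reacts, the tertiary C10 hydroxyl does not.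

Step 17
Reactants: 22 angelate
Product: 23 C10 acetate
Conditions: Ac2O, DMAP, Et3N, CH2Cl2, 23 to 40 °C
Reagents that add atoms: acetic anhydride CC(=O)OC(C)=O
Why: Acyl-pyridinium catalysed acetylation of the tertiary alcohol under basic conditions, which do not ionise the allylic position.

Step 18
Reactants: 23 diester
Product: 24 C5 β allylic alcohol
Conditions: DDQ, CH2Cl2/pH 7 buffer, 0 °C
Reagents that add atoms: none
Why: Oxidative cleavage of the 4-methoxybenzyl ether by hydride abstraction at the benzylic position; esters, the silyl ether and the alkenes are untouched.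

Step 19
Reactants: 24 allylic alcohol
Product: 25 1β,6β-epoxy alcohol
Conditions: VO(acac)2 (cat.), t-BuOOH, CH2Cl2, 0 to 23 °C
Reagents that add atoms: tert-butyl hydroperoxide CC(C)(C)OO
Why: Directed epoxidation of the tetrasubstituted C1=C6 alkene from the face of the C5 hydroxyl; the isopropenyl and angelate alkenes have no directing hydroxyl, and the face of the epoxide has no bearing on the later steps.

Step 20
Reactants: 25 epoxy alcohol
Product: 26 C12 allylic alcohol (5,12-diol)
Conditions: SeO2 (cat.), t-BuOOH, CH2Cl2, 23 °C
Reagents that add atoms: selenium dioxide O=[Se]=O; tert-butyl hydroperoxide CC(C)(C)OO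
Why: Allylic oxidation by ene reaction and [2,3] shift at the methyl of the only electron-rich alkene left; the C7 methine is shielded by its two substituted neighbours, and any enal formed converges in the next step.

Step 21
Reactants: 26 diol
Product: 27 keto enal (C5 ketone, C12 aldehyde)
Conditions: Dess–Martin periodinane, NaHCO3, CH2Cl2, 0 to 23 °C
Reagents that add atoms: none
Why: One buffered oxidation converts both the secondary C5 carbinol and the primary allylic alcohol, mild enough not to epimerise C4 or eliminate the C3 silyl ether.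

Step 22
Reactants: 27 keto enal
Product: 28 epoxy keto acid (fragmentation precursor)
Conditions: NaClO2, NaH2PO4, 2-methyl-2-butene, t-BuOH/H2O, 0 to 23 °C
Reagents that add atoms: sodium chlorite [Na+].[O-]Cl=O
Why: Pinnick oxidation of the enal to the 2-substituted acrylic acid; the scavenger traps hypochlorous acid and protects the alkenes.

Step 23
Reactants: 28 epoxy keto acid; 29 p-toluenesulfonyl hydrazide
Product: 31 cyclodec-5-yn-1-one acid (3R,4S,7R,8R,10S), via tosylhydrazone 30 (not isolated)
Conditions: AcOH/CH2Cl2 1:1, –20 to 23 °C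
Reagents that add atoms: none
Why: Condensation at the C5 ketone gives tosylhydrazone 30, whose nitrogen lone pair opens the epoxide at C6 (C6–O cleavage) to a C1 carbinol carrying a C5=C6 alkenyl diazene. Collapse of the C1 carbinol to the ketone then cleaves the C1–C6 bond, which lies in the plane of the alkenyl diazene, and expels dinitrogen and p-toluenesulfinate to leave the C5≡C6 triple bond. This is the Eschenmoser–Tanabe fragmentation, and the closest precedent is the conversion of the parent ring-fusion octalone oxide into cyclodec-5-ynone. The ten-membered ring is not closed by bond formation but released by cutting the bond shared by rings A and B, so no cyclisation mode, dilution or ring-closure entropy is involved. No stereocentre is formed: C3, C4, C7, C8 and C10 are spectators, and both epoxide carbons lose their configuration, so either epoxide face would serve. The step needs hydrazone formation at the single ketone to outrun acid opening of the epoxide and enolisation at C4. The low temperature and the fully substituted epoxide carbons, which resist attack by acetate or by the C12 acid, should secure this. The esters, the silyl ether and the acrylic acid are inert under these conditions.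

Step 24
Reactants: 31 alkynoic acid
Product: 32 enol lactone (O–C6, C5=C6)
Conditions: Ph3PAuNTf2 (cat.), CH2Cl2, 23 °C
Reagents that add atoms: none
Why: Gold-catalysed 5-exo-dig addition of the carboxylic acid to the activated alkyne (anti oxyauration, then protodeauration); the five-membered mode places oxygen on C6, not C5.

Step 25
Reactants: 32 enol lactone
Product: 33 cis-fused lactone, C3 silyl ether
Conditions: Et3SiH, CF3CO2H, CH2Cl2, –20 to 0 °C
Reagents that add atoms: none
Why: Ionic hydrogenation: protonation at C5 gives the lactone-stabilised oxocarbenium ion at C6, and the silane delivers hydride from the face opposite the C7–C8 bond, so H-6 ends cis to H-7; the electron-poor methylene and angelate alkenes are not protonated.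

Step 26
Reactants: 33 silyl ether
Product: 34 target
Conditions: HF·pyridine, THF, 0 to 23 °C
Reagents that add atoms: none
Why: Fluoride desilylation under weakly acidic conditions avoids retro-aldol cleavage of the β-hydroxy ketone and acyl migration.

## Compound list

1 | (R)-(–)-carvone, (5R)-2-methyl-5-(prop-1-en-2-yl)cyclohex-2-en-1-one | O=C1C[C@H](C(C)=C)CC=C1C | starting material
2 | (1R,5R)-cis-carveol, hydroxyl cis to the isopropenyl group | O[C@@H]1C[C@H](C(C)=C)CC=C1C | intermediate
3 | 9α,10α-epoxide of 2, epoxide cis to the hydroxyl | O[C@@H]1C[C@H](C(C)=C)C[C@@H]2O[C@]12C | intermediate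
4 | 9β-phenylselanyl-1α,10α-diol | O[C@@H]1C[C@H](C(C)=C)C[C@@H]([Se]c2ccccc2)[C@]1(C)O | intermediate
5 | selenoxide of 4 (configuration at selenium undefined) | O[C@@H]1C[C@H](C(C)=C)C[C@@H]([Se](=O)c2ccccc2)[C@]1(C)O | intermediate
6 | 1α,10α-dihydroxy-10β-methyl-7α-isopropenylcyclohex-8-ene | O[C@@H]1C[C@H](C(C)=C)C=C[C@]1(C)O | intermediate
7 | 8α,9α-epoxide of 6 | O[C@@H]1C[C@H](C(C)=C)[C@@H]2O[C@@H]2[C@]1(C)O | intermediate
8 | 1α,8α,10α-trihydroxy-10β-methyl-7α-isopropenylcyclohexane | O[C@@H]1C[C@H](C(C)=C)[C@H](O)C[C@]1(C)O | intermediate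
9 | dibutylstannylene acetal of the C1/C10 diol of 8 | CCCC[Sn]1(CCCC)O[C@@H]2C[C@H](C(C)=C)[C@H](O)C[C@]2(C)O1 | intermediate
10 | 8α,10α-dihydroxy-10β-methyl-7α-isopropenylcyclohexan-1-one | O=C1C[C@H](C(C)=C)[C@H](O)C[C@]1(C)O | intermediate
11 | 8α,10α-O-(di-tert-butylsilylene) derivative of 10 | O=C1C[C@H](C(C)=C)[C@H]2C[C@]1(C)O[Si](C(C)(C)C)(C(C)(C)C)O2 | intermediate
12 | 1-bromo-6-formyl-cyclohex-1(6)-ene with 7α-isopropenyl, 10β-methyl and the 8α,10α-silylene | BrC1=C(C=O)[C@H](C(C)=C)[C@H]2C[C@]1(C)O[Si](C(C)(C)C)(C(C)(C)C)O2 | intermediate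
13 | anti homoallylic alcohol: C6 carries CH(OH)–CH(CH3)–CH=CH2 (C5 R, C4 R) | BrC1=C([C@H](O)[C@H](C)C=C)[C@H](C(C)=C)[C@H]2C[C@]1(C)O[Si](C(C)(C)C)(C(C)(C)C)O2 | intermediate
14 | C5 4-methoxybenzyl ether of 13 | BrC1=C([C@H](OCc3ccc(OC)cc3)[C@H](C)C=C)[C@H](C(C)=C)[C@H]2C[C@]1(C)O[Si](C(C)(C)C)(C(C)(C)C)O2 | intermediate
15 | methyl ketone: C6 carries CH(OPMB)–CH(CH3)–C(=O)CH3 | BrC1=C([C@H](OCc3ccc(OC)cc3)[C@H](C)C(C)=O)[C@H](C(C)=C)[C@H]2C[C@]1(C)O[Si](C(C)(C)C)(C(C)(C)C)O2 | intermediate
16 | 1(6)-octalin-3-one: 4β-methyl, 5β-OPMB, 7α-isopropenyl, 10β-methyl, 8α,10α-silylene | COc1ccc(CO[C@@H]2[C@H](C)C(=O)CC3=C2[C@H](C(C)=C)[C@H]4C[C@]3(C)O[Si](C(C)(C)C)(C(C)(C)C)O4)cc1 | intermediate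
17 | 3β-alcohol of 16 (cis to the C4 methyl) | COc1ccc(CO[C@@H]2[C@H](C)[C@H](O)CC3=C2[C@H](C(C)=C)[C@H]4C[C@]3(C)O[Si](C(C)(C)C)(C(C)(C)C)O4)cc1 | intermediate
18 | 3β-tert-butyldimethylsilyl ether of 17 | COc1ccc(CO[C@@H]2[C@H](C)[C@H](O[Si](C)(C)C(C)(C)C)CC3=C2[C@H](C(C)=C)[C@H]4C[C@]3(C)O[Si](C(C)(C)C)(C(C)(C)C)O4)cc1 | intermediate
19 | 8α,10α-diol: 3β-OTBS, 4β-methyl, 5β-OPMB octalin | COc1ccc(CO[C@@H]2[C@H](C)[C@H](O[Si](C)(C)C(C)(C)C)CC3=C2[C@H](C(C)=C)[C@H](O)C[C@]3(C)O)cc1 | intermediate
20 | angelic acid, (Z)-2-methylbut-2-enoic acid | C/C=C(/C)C(=O)O | starting material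
21 | angelic 2,4,6-trichlorobenzoic anhydride | C/C=C(/C)C(=O)OC(=O)c1c(Cl)cc(Cl)cc1Cl | intermediate
22 | 8α-angelate of 19 (10α-hydroxyl free) | COc1ccc(CO[C@@H]2[C@H](C)[C@H](O[Si](C)(C)C(C)(C)C)CC3=C2[C@H](C(C)=C)[C@H](OC(=O)/C(C)=C\C)C[C@]3(C)O)cc1 | intermediate
23 | 10α-acetate of 22 | COc1ccc(CO[C@@H]2[C@H](C)[C@H](O[Si](C)(C)C(C)(C)C)CC3=C2[C@H](C(C)=C)[C@H](OC(=O)/C(C)=C\C)C[C@]3(C)OC(C)=O)cc1 | intermediate
24 | 5β-hydroxy-1(6)-octalin: 3β-OTBS, 4β-methyl, 7α-isopropenyl, 8α-angelate, 10α-acetate | O[C@@H]1[C@H](C)[C@H](O[Si](C)(C)C(C)(C)C)CC2=C1[C@H](C(C)=C)[C@H](OC(=O)/C(C)=C\C)C[C@]2(C)OC(C)=O | intermediate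
25 | 1β,6β-epoxide of 24 | O[C@@H]1[C@H](C)[C@H](O[Si](C)(C)C(C)(C)C)C[C@]23O[C@@]21[C@H](C(C)=C)[C@H](OC(=O)/C(C)=C\C)C[C@]3(C)OC(C)=O | intermediate
26 | 12-hydroxy derivative of 25 (C7 carries C(=CH2)CH2OH) | O[C@@H]1[C@H](C)[C@H](O[Si](C)(C)C(C)(C)C)C[C@]23O[C@@]21[C@H](C(CO)=C)[C@H](OC(=O)/C(C)=C\C)C[C@]3(C)OC(C)=O | intermediate
27 | 1β,6β-epoxy-5-ketone with C7 carrying C(=CH2)CHO | O=C1[C@H](C)[C@H](O[Si](C)(C)C(C)(C)C)C[C@]23O[C@@]21[C@H](C(C=O)=C)[C@H](OC(=O)/C(C)=C\C)C[C@]3(C)OC(C)=O | intermediate
28 | 1β,6β-epoxy-octal-5-one acid: C7 acrylic acid, 3β-OTBS, 4β-methyl, 8α-angelate, 10α-acetate | O=C1[C@H](C)[C@H](O[Si](C)(C)C(C)(C)C)C[C@]23O[C@@]21[C@H](C(=C)C(=O)O)[C@H](OC(=O)/C(C)=C\C)C[C@]3(C)OC(C)=O | intermediate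
29 | p-toluenesulfonyl hydrazide | Cc1ccc(S(=O)(=O)NN)cc1 | starting material
30 | C5 tosylhydrazone of 28 (C=N geometry undefined) | Cc1ccc(cc1)S(=O)(=O)NN=C2[C@H](C)[C@H](O[Si](C)(C)C(C)(C)C)C[C@]34O[C@@]32[C@H](C(=C)C(=O)O)[C@H](OC(=O)/C(C)=C\C)C[C@]4(C)OC(C)=O | intermediate
31 | (3R,4S,7R,8R,10S)-cyclodec-5-yn-1-one: C7 acrylic acid, 3-OTBS, 4-methyl, 8-angelate, 10-acetate | C=C(C(=O)O)[C@H]1C#C[C@H](C)[C@H](O[Si](C)(C)C(C)(C)C)CC(=O)[C@@](C)(OC(C)=O)C[C@H]1OC(=O)/C(C)=C\C | intermediate
32 | enol lactone: O–C6, C5=C6 with the lactone oxygen cis to C4 | C=C1C(=O)O/C2=C\[C@H](C)[C@H](O[Si](C)(C)C(C)(C)C)CC(=O)[C@@](C)(OC(C)=O)C[C@@H](OC(=O)/C(C)=C\C)[C@@H]12 | intermediate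
33 | 3-O-tert-butyldimethylsilyl ether of the target (cis lactone) | C=C1C(=O)O[C@H]2C[C@H](C)[C@H](O[Si](C)(C)C(C)(C)C)CC(=O)[C@@](C)(OC(C)=O)C[C@@H](OC(=O)/C(C)=C\C)[C@@H]12 | intermediate
34 | (3R,4S,6S,7S,8R,10S)-10-acetoxy-8-angeloyloxy-3-hydroxy-1-oxogermacr-11(13)-en-12,6-olide | C=C1C(=O)O[C@H]2C[C@H](C)[C@H](O)CC(=O)[C@@](C)(OC(C)=O)C[C@@H](OC(=O)/C(C)=C\C)[C@@H]12 | target

## Step count and least certain steps

Total step count: 26. Longest linear sequence: 26 steps (1 to 34); reagent preparation is not counted.

**Step 23 (key step).** Condensation at the hindered C5 ketone, flanked by C4 and the quaternary C6, may be slow. Acid opening of the epoxide (by acetic acid or by the C12 carboxyl) or epimerisation at C4 could then compete. Fallback, from 28 back to 31: 28 is condensed with 1-amino-2-phenylaziridine in CH2Cl2 to the N-aziridinyl imine F1. Warming F1 in toluene extrudes styrene and dinitrogen and triggers the same C1–C6 cleavage under neutral conditions, giving 31.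

**Step 12.** Equilibration to the more substituted C4 enolate would allow β-elimination of the C5 alkoxide, and oxidative addition at the hindered bromide may be slow. Fallback, from 15 back to 16: Stille coupling of 15 with tributyl(vinyl)stannane and Pd(PPh3)4 gives the C1-vinyl methyl ketone F2. Kinetic enolisation (LDA, Et3SiCl, –78 °C) gives the triethylsilyl enol ether F3. Ring-closing metathesis with the second-generation Grubbs catalyst forms C2=C3 and gives the cyclic silyl dienol ether F4. Mild aqueous acid then protonates C2 and releases 16.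

**Step 6.** Oxidation could also occur at C8 if a six-membered stannylene across the 1,3-diol forms beside the five-membered one. Fallback, from 8 back to 11: the order of steps 6 and 7 is reversed. (t-Bu)2Si(OTf)2 bridges the 1,3-diaxial C8/C10 diol of 8 to the silylene alcohol F5, whose single free hydroxyl at C1 is oxidised with Dess–Martin periodinane to 11.

**Step 20.** The ene reaction could take the C7 methine hydrogen instead of a methyl hydrogen, and selenous acid could open the tetrasubstituted epoxide. Fallback, from 25 back to 27: Dess–Martin oxidation of 25 gives the isopropenyl epoxy ketone F6. Ene chlorination with Ca(OCl)2 and CO2 in CH2Cl2/H2O gives the allylic chloride F7. Kornblum-type oxidation with N-methylmorpholine N-oxide and KI in MeCN gives 27.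

**Step 25 (with step 24).** The acyloxocarbenium ion could lose the C7 proton and drift to the conjugated furanone, hydride could arrive from the wrong face, and in step 24 the C1 carbonyl could attack the gold-activated alkyne across the ring.

## Further compounds

F1 | step 23 | N-(2-phenylaziridin-1-yl)imine of 28 (aziridine carbon and C=N geometry undefined) | c1ccccc1C1CN1N=C1[C@H](C)[C@H](O[Si](C)(C)C(C)(C)C)C[C@]23O[C@@]21[C@H](C(=C)C(=O)O)[C@H](OC(=O)/C(C)=C\C)C[C@]3(C)OC(C)=O
F2 | step 12 | C1-vinyl analogue of 15 | C=CC1=C([C@H](OCc3ccc(OC)cc3)[C@H](C)C(C)=O)[C@H](C(C)=C)[C@H]2C[C@]1(C)O[Si](C(C)(C)C)(C(C)(C)C)O2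
F3 | step 12 | triethylsilyl enol ether of F2 (C3(OSiEt3)=CH2) | C=CC1=C([C@H](OCc3ccc(OC)cc3)[C@H](C)C(=C)O[Si](CC)(CC)CC)[C@H](C(C)=C)[C@H]2C[C@]1(C)O[Si](C(C)(C)C)(C(C)(C)C)O2
F4 | step 12 | cyclic silyl dienol ether (ring A closed, C2=C3–OSiEt3, C1=C6) | COc1ccc(CO[C@@H]2[C@H](C)C(O[Si](CC)(CC)CC)=CC3=C2[C@H](C(C)=C)[C@H]4C[C@]3(C)O[Si](C(C)(C)C)(C(C)(C)C)O4)cc1
F5 | step 6 | 8α,10α-O-(di-tert-butylsilylene) derivative of 8 with free 1α-hydroxyl | O[C@@H]1C[C@H](C(C)=C)[C@H]2C[C@]1(C)O[Si](C(C)(C)C)(C(C)(C)C)O2
F6 | step 20 | 1β,6β-epoxy-5-ketone with intact isopropenyl group | O=C1[C@H](C)[C@H](O[Si](C)(C)C(C)(C)C)C[C@]23O[C@@]21[C@H](C(C)=C)[C@H](OC(=O)/C(C)=C\C)C[C@]3(C)OC(C)=O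
F7 | step 20 | allylic chloride of F6 (C7 carries C(=CH2)CH2Cl) | O=C1[C@H](C)[C@H](O[Si](C)(C)C(C)(C)C)C[C@]23O[C@@]21[C@H](C(CCl)=C)[C@H](OC(=O)/C(C)=C\C)C[C@]3(C)OC(C)=O
A1 | alternative 1 | ten-membered 1,6,8-trione with the O3 to O10 tetraisopropyldisiloxane bridge | O=C1C[C@@H]2[C@@H](C)CC(=O)CC(=O)C[C@]1(C)O[Si](C(C)C)(C(C)C)O[Si](C(C)C)(C(C)C)O2
A2 | alternative 2 | furan-fused ten-membered ring with C4 set, C1 dioxolane and silyl ethers at C3, C8 and C10 | c1coc2c1[C@H](O[Si](CC)(CC)CC)C[C@](C)(O[Si](CC)(CC)CC)C3(OCCO3)C[C@@H](O[Si](C(C)C)(C(C)C)C(C)C)[C@@H](C)C2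
A3 | alternative 3 | ten-membered homoallylic alcohol with C7 and C8 set | C=C(CO[Si](C)(C)C(C)(C)C)[C@H]1[C@@H](O[Si](C)(C)C(C)(C)C)C[C@H](C)[C@H](OCc2ccc(OC)cc2)CC3(OCCO3)[C@@](C)(O)C[C@H]1O
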